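**Plan**
Retrosynthesis: remove the O8 methacrylate; open the furanone at O10–C3 and C2–C3 (key step), which turns the ten-membered carbocycle into a seven-membered lactone with C3 esterified to O8; then cut that O8–C3 ester, the O6–C12 lactone and the C6–C7 bond.
Forward: C6–C7 is joined by Nozaki–Hiyama allylation, the γ-lactone and then the seven-membered lactone are closed, the C2 enolate takes the C3 acyl group from O8 (ring expansion 7 → 10) and O10 closes the furanone; methacrylation and desilylation finish.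
Enabling feature: O8 lies five bonds from C2 (O8–C8–C9–C10–C1–C2), the exocyclic C4=C15 makes the C3 acyl group non-enolisable, quaternary C10 leaves C2 as the only enolisable carbon, and O10 sits 1,4 to C3 for five-ring closure.
Stereochemistry: C10 is bought ((R)-linalool); C8 comes from organocatalytic α-oxyamination; C5 from a lipase resolution; C6 and C7 are made together in the allylation, relayed from C5 and C8.

Key step: step 17

Remark: locants C1–C15 are those of the target's germacrane skeleton (C14 = methyl on C10, C15 = methylene on C4, C13 = lactone methylene); TMP-oxy = 2,2,6,6-tetramethylpiperidin-1-yloxy; (R)-linalool is assumed available in high ee, and the amine catalyst of step 3 is used as whichever enantiomer gives the 2S aldehyde.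

Step 1
Reactants: 1 (R)-(−)-linalool
Product: 2 (R)-linalool triethylsilyl ether
Conditions: TESOTf, 2,6-lutidine, CH2Cl2, 0 °C
Reagents that add atoms: triethylsilyl triflate, CC[Si](CC)(CC)OS(=O)(=O)C(F)(F)F
Why: Silyl triflate/lutidine silylation of a tertiary alcohol masks the C10 hydroxyl, which would otherwise lactolise the C7 aldehyde and later act as an alkoxide, and touches no stereocenter.

Step 2
Reactants: 2 (R)-linalool triethylsilyl ether
Product: 4 (4R)-4-methyl-4-(triethylsilyloxy)hex-5-enal, via ozonide 3 (not isolated)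
Conditions: O3 (1 equiv, Sudan III end point), CH2Cl2, −78 °C; then Me2S
Reagents that add atoms: ozone, [O-][O+]=O
Why: Chemoselective ozonolysis should cleave the electron-rich trisubstituted alkene well before the hindered monosubstituted vinyl group, giving the C7 aldehyde with C10 untouched.

Step 3
Reactants: 4 (4R)-4-methyl-4-(triethylsilyloxy)hex-5-enal
Product: 5 (2S,4R)-4-methyl-2-(TMP-oxy)-4-(triethylsilyloxy)hex-5-enal
Conditions: TEMPO (1.2 equiv), CuCl2 (10 mol %), 5-benzyl-2,2,3-trimethylimidazolidin-4-one·TFA (20 mol %), air, acetone, 0 °C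
Reagents that add atoms: TEMPO, CC1(C)CCCC(C)(C)N1[O]
Why: Enamine-mediated α-oxyamination (amine/copper dual catalysis) sets the C8–O stereocenter by catalyst control, the remote C10 center having no say, and leaves a bulky, base-stable alkoxyamine as the C8 protecting group.

Step 4
Reactants: 5 (2S,4R)-4-methyl-2-(TMP-oxy)-4-(triethylsilyloxy)hex-5-enal; 6 methyl propiolate
Product: 8 methyl (4S,6R)-3-hydroxy-6-methyl-2-methylene-4-(TMP-oxy)-6-(triethylsilyloxy)oct-7-enoate (C3 epimers), via vinylalane 7 (not isolated)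
Conditions: 6, DIBAL-H, NMO, THF, 0 °C; then 5, 0 °C → rt
Reagents that add atoms: none
Why: Vinylalumination (Morita–Baylis–Hillman-type addition of the α-aluminated acrylate formed by hydroalumination of the propiolate) attaches C11 to the hindered aldehyde without amine base, so C8 should not epimerise, and the new carbinol center is erased in step 5.

Step 5
Reactants: 8 Morita–Baylis–Hillman-type adduct
Product: 9 methyl (2Z,4S,6R)-2-(bromomethyl)-6-methyl-4-(TMP-oxy)-6-(triethylsilyloxy)octa-2,7-dienoate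
Conditions: NBS, Me2S, CH2Cl2, 0 °C → rt
Reagents that add atoms: N-bromosuccinimide, O=C1CCC(=O)N1Br
Why: Corey–Kim-type bromination of a Morita–Baylis–Hillman alcohol proceeds by SN2′ displacement to the thermodynamically preferred (Z)-2-(bromomethyl)enoate, moving the leaving group to C13 and making C7 sp2.

Step 6
Reactants: 9 (Z)-bromomethyl enoate
Product: 10 (2Z,4S,6R)-2-(bromomethyl)-6-methyl-4-(TMP-oxy)-6-(triethylsilyloxy)octa-2,7-dien-1-ol
Conditions: DIBAL-H (2.2 equiv), CH2Cl2, −78 °C
Reagents that add atoms: none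
Why: DIBAL-H 1,2-reduction of the enoate at low temperature leaves the allylic bromide intact and removes the conjugating ester, whose absence is what should allow the anti-selective allylchromium addition of step 11.

Step 7
Reactants: 11 tert-butyl acrylate; 12 (E)-crotonaldehyde
Product: 13 rac-tert-butyl (E)-3-hydroxy-2-methylenehex-4-enoate
Conditions: DABCO (0.5 equiv), neat, rt
Reagents that add atoms: none
Why: The Morita–Baylis–Hillman reaction of an acrylate with an enal assembles the C3–C6 unit with its C4 methylene in one operation, racemic at C5.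

Step 8
Reactants: 13 rac-tert-butyl (E)-3-hydroxy-2-methylenehex-4-enoate
Product: 14 tert-butyl (S,E)-3-hydroxy-2-methylenehex-4-enoate
Conditions: Burkholderia cepacia lipase (immobilised), vinyl acetate, MTBE, 30 °C, to just past half conversion; chromatography
Reagents that add atoms: none
Why: Lipase-catalysed kinetic resolution (hydrolase, irreversible transesterification) should acylate the (R)-alcohol, in line with the empirical size rule for secondary alcohols, and leave the (S)-alcohol that carries the C5 configuration of the target.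

Step 9
Reactants: 14 tert-butyl (S,E)-3-hydroxy-2-methylenehex-4-enoate
Product: 15 tert-butyl (S,E)-3-(tert-butyldimethylsilyloxy)-2-methylenehex-4-enoate
Conditions: TBSCl, imidazole, DMF, rt
Reagents that add atoms: tert-butyldimethylsilyl chloride, CC(C)(C)[Si](C)(C)Cl
Why: Standard silylation protects C5–OH with a group that should last to the final step and acts as the non-chelating Felkin–Anh control element in step 11.

Step 10
Reactants: 15 TBS ether
Product: 17 tert-butyl (R)-3-(tert-butyldimethylsilyloxy)-2-methylene-4-oxobutanoate, via ozonide 16 (not isolated)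
Conditions: O3 (1 equiv, Sudan III end point), CH2Cl2, −78 °C; then Me2S
Reagents that add atoms: ozone, [O-][O+]=O
Why: Chemoselective ozonolysis should cleave the electron-rich propenyl group and spare the electron-poor acrylate alkene, unmasking the C6 aldehyde under neutral conditions that do not epimerise the α-silyloxy center.

Step 11
Reactants: 10 (Z)-bromo allylic alcohol; 17 C3–C6 aldehyde
Product: 19 C3 tert-butyl ester 6,12-diol (5-OTBS; 8-O-TMP; 10-OTES; C1=C2 vinyl; target configuration at C5–C8 and C10), via allylchromium 18 (not isolated)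
Conditions: CrCl2 (5 equiv), THF, 0 °C → rt; aq NH4Cl
Reagents that add atoms: none
Why: In this Nozaki–Hiyama allylation the allylchromium(III) species adds through C7 in a chair transition state, so C6 and C7 are set together: C6 by Felkin–Anh attack anti to the C5 silyloxy group, C7 anti to C6 because the C8 substituent sits equatorial, and the C7 face by C8 (C8–H eclipsing the alkene to avoid A1,3 strain, the bulky aminoxy group antiperiplanar to the forming bond), three preferences that all point to the target configuration, while the reagent is aldehyde-selective and tolerant of esters and hydroxyl groups.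

Step 12
Reactants: 19 6,12-diol
Product: 22 trans-α-methylene-γ-butyrolactone with C3 tert-butyl ester (5-OTBS; 8-O-TMP; 10-OTES), via hydroxy enal 20 (not isolated), via lactol 21 (not isolated)
Conditions: activated MnO2 (30 equiv), CH2Cl2, rt
Reagents that add atoms: none
Why: Tandem allylic oxidation and lactol oxidation with MnO2 should convert the 2-methylene-1,4-diol into the trans-fused α-methylene-γ-butyrolactone, C6–OH being the only hydroxyl free to close because O5 and O8 are protected.

Step 13
Reactants: 22 lactone tert-butyl ester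
Product: 24 C3 carboxylic acid (5-OTBS; 8-O-TMP; 10-OTES), via silyl ester 23 (not isolated)
Conditions: TMSOTf, 2,6-lutidine, CH2Cl2, 0 °C; aq citric acid work-up
Reagents that add atoms: none
Why: Silyl triflate/lutidine cleavage of a tert-butyl ester (loss of isobutene, silyl ester hydrolysed on work-up) frees the C3 acid without protic acid, so the silyl ethers, the alkoxyamine and the methylene lactone should survive.

Step 14
Reactants: 24 C3 carboxylic acid
Product: 25 8-hydroxy C3 acid (5-OTBS; 10-OTES)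
Conditions: Zn dust, AcOH, THF, 40 °C
Reagents that add atoms: none
Why: Reductive N–O cleavage of the alkoxyamine with zinc in acetic acid liberates the C8 hydroxyl with retention, and the nearly anhydrous medium is chosen so that the tertiary TES and secondary TBS ethers are kept.

Step 15
Reactants: 25 8-hydroxy C3 acid
Product: 27 bicyclic bis-lactone with C3 on O8 (seven-membered) and C12 on O6 (five-membered); 5-OTBS; 10-OTES; vinyl on C10, via mixed anhydride 26 (not isolated)
Conditions: MNBA, DMAP, CH2Cl2, rt, slow addition (final 1 mM)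
Reagents that add atoms: none
Why: Shiina lactonisation (the acid is activated as the mixed anhydride 26 with 2-methyl-6-nitrobenzoic acid, then DMAP acyl transfer at high dilution) should close the seven-membered lactone on the only free hydroxyl with retention at C8, parking the non-enolisable C3 acyl group on O8.

Step 16
Reactants: 27 bis-lactone with vinyl group
Product: 28 bis-lactone methyl ketone (C1 acetyl on C10; 5-OTBS; 10-OTES)
Conditions: Pd(Quinox)Cl2 (5 mol %), AgSbF6 (12 mol %), aq TBHP, CH2Cl2, 0 °C → rt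
Reagents that add atoms: tert-butyl hydroperoxide, CC(C)(C)OO
Why: Wacker-type oxidation with TBHP as oxidant converts the monosubstituted vinyl group of a protected allylic alcohol into the methyl ketone with Markovnikov selectivity and should leave the two electron-poor 1,1-disubstituted alkenes alone.

Step 17
Reactants: 28 bis-lactone methyl ketone
Product: 30 8-O-demethacryloyl-5-O-TBS-isogoiazensolide, via diketone 29 (not isolated)
Conditions: LiHMDS (1.1 equiv), THF (5 mM), −78 → −30 °C; AcOH, −78 °C; then TsOH·H2O (0.3 equiv), wet CH2Cl2, 0 °C → rt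
Reagents that add atoms: none
Why: Proposed new method: LiHMDS can enolise 28 only at C2 (C10 is quaternary and the C3 acyl group has no α-hydrogen), and this enolate should attack the lactone carbonyl C3 held on O8 through a seven-membered transition state (7-exo-trig), the adduct collapsing with C3–O8 cleavage so that the seven-membered lactone expands to the ten-membered β-diketone 29. The closest known reactions are the Claisen acylation of ketone enolates by lactones and the acylation of α-silyloxy methyl ketone enolates followed by acid cyclodehydration, the classical route to 3(2H)-furanones; new is the intramolecular, ring-expanding topology. The ten-membered ring therefore closes by C2–C3 bond formation in a small-ring transition state instead of an end-to-end macrocyclisation, and under acid the C10 oxygen (TES lost) adds to C3 (5-exo-trig) and water is eliminated across C2–C3 to give the furanone bridge. No stereocenter is formed or endangered: C10 is quaternary, C5–C8 are not α to the enolate, and the alkoxide released at C8 should be protonated at once by the far more acidic β-diketone, so no base remains to translactonise the 6,12-lactone. The step needs attack at C3 rather than at the γ-lactone carbonyl C12 or a Michael terminus, which transition-state ring size should secure (seven-membered for C3, eight for C12 and C13, nine for C15), and it needs O10 rather than the new C8 hydroxyl to close onto the diketone, which the hindered C1 carbonyl and the more stable endocyclic vinylogous ester should favour.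

Step 18
Reactants: 30 8-O-demethacryloyl-5-O-TBS-isogoiazensolide
Product: 31 5-O-TBS-isogoiazensolide
Conditions: methacrylic anhydride, Et3N, DMAP (cat.), CH2Cl2, 0 °C
Reagents that add atoms: methacrylic anhydride, C=C(C)C(=O)OC(=O)C(C)=C
Why: DMAP-catalysed acylation esterifies the only free hydroxyl (C8–OH), C5–OH being silylated.

Step 19
Reactants: 31 5-O-TBS-isogoiazensolide
Product: 32 isogoiazensolide
Conditions: HF·pyridine, pyridine, THF, 0 °C → rt
Reagents that add atoms: none
Why: Buffered HF·pyridine desilylation should remove the secondary TBS ether without base, so the methacrylate, the methylene lactone and the dienone are not exposed to nucleophiles.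

**Compound list**
1 | (R)-(−)-linalool | CC(C)=CCC[C@@](C)(O)C=C | starting material
2 | (R)-linalool triethylsilyl ether | CC(C)=CCC[C@@](C)(O[Si](CC)(CC)CC)C=C | intermediate
3 | ozonide of 2 at the trisubstituted alkene | CC1(C)OOC(CC[C@@](C)(O[Si](CC)(CC)CC)C=C)O1 | intermediate
4 | (4R)-4-methyl-4-(triethylsilyloxy)hex-5-enal | O=CCC[C@@](C)(O[Si](CC)(CC)CC)C=C | intermediate
5 | (2S,4R)-4-methyl-2-(TMP-oxy)-4-(triethylsilyloxy)hex-5-enal | O=C[C@@H](ON1C(C)(C)CCCC1(C)C)C[C@@](C)(O[Si](CC)(CC)CC)C=C | intermediate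
6 | methyl propiolate | C#CC(=O)OC | starting material
7 | [1-(methoxycarbonyl)vinyl]diisobutylaluminium | C=C(C(=O)OC)[Al](CC(C)C)CC(C)C | intermediate
8 | methyl (4S,6R)-3-hydroxy-6-methyl-2-methylene-4-(TMP-oxy)-6-(triethylsilyloxy)oct-7-enoate, C3 epimers | COC(=O)C(=C)C(O)[C@@H](ON1C(C)(C)CCCC1(C)C)C[C@@](C)(O[Si](CC)(CC)CC)C=C | intermediate
9 | methyl (2Z,4S,6R)-2-(bromomethyl)-6-methyl-4-(TMP-oxy)-6-(triethylsilyloxy)octa-2,7-dienoate | COC(=O)/C(CBr)=C/[C@@H](ON1C(C)(C)CCCC1(C)C)C[C@@](C)(O[Si](CC)(CC)CC)C=C | intermediate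
10 | (2Z,4S,6R)-2-(bromomethyl)-6-methyl-4-(TMP-oxy)-6-(triethylsilyloxy)octa-2,7-dien-1-ol | OC/C(CBr)=C/[C@@H](ON1C(C)(C)CCCC1(C)C)C[C@@](C)(O[Si](CC)(CC)CC)C=C | intermediate
11 | tert-butyl acrylate | C=CC(=O)OC(C)(C)C | starting material
12 | (E)-crotonaldehyde | C/C=C/C=O | starting material
13 | rac-tert-butyl (E)-3-hydroxy-2-methylenehex-4-enoate | C=C(C(=O)OC(C)(C)C)C(O)/C=C/C | intermediate
14 | tert-butyl (S,E)-3-hydroxy-2-methylenehex-4-enoate | C=C(C(=O)OC(C)(C)C)[C@@H](O)/C=C/C | intermediate
15 | tert-butyl (S,E)-3-(tert-butyldimethylsilyloxy)-2-methylenehex-4-enoate | C=C(C(=O)OC(C)(C)C)[C@@H](O[Si](C)(C)C(C)(C)C)/C=C/C | intermediate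
16 | ozonide of 15 at the propenyl group | CC1OOC([C@H](O[Si](C)(C)C(C)(C)C)C(=C)C(=O)OC(C)(C)C)O1 | intermediate
17 | tert-butyl (R)-3-(tert-butyldimethylsilyloxy)-2-methylene-4-oxobutanoate | C=C(C(=O)OC(C)(C)C)[C@@H](O[Si](C)(C)C(C)(C)C)C=O | intermediate
18 | allylchromium(III) dichloride from 10 (η1 form drawn) | OC/C(C[Cr](Cl)Cl)=C/[C@@H](ON1C(C)(C)CCCC1(C)C)C[C@@](C)(O[Si](CC)(CC)CC)C=C | intermediate
19 | C3 tert-butyl ester 6,12-diol (5-OTBS, 8-O-TMP, 10-OTES, vinyl on C10; target configuration at C5–C8, C10) | C=C(C(=O)OC(C)(C)C)[C@@H](O[Si](C)(C)C(C)(C)C)[C@@H](O)[C@H](C(=C)CO)[C@@H](ON1C(C)(C)CCCC1(C)C)C[C@@](C)(O[Si](CC)(CC)CC)C=C | intermediate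
20 | 6-hydroxy C12 enal from 19 | C=C(C(=O)OC(C)(C)C)[C@@H](O[Si](C)(C)C(C)(C)C)[C@@H](O)[C@H](C(=C)C=O)[C@@H](ON1C(C)(C)CCCC1(C)C)C[C@@](C)(O[Si](CC)(CC)CC)C=C | intermediate
21 | 6,12-lactol from 20 (C12 epimers) | C=C(C(=O)OC(C)(C)C)[C@@H](O[Si](C)(C)C(C)(C)C)[C@H]1OC(O)C(=C)[C@@H]1[C@@H](ON2C(C)(C)CCCC2(C)C)C[C@@](C)(O[Si](CC)(CC)CC)C=C | intermediate
22 | trans-α-methylene-γ-butyrolactone (6,12) with C3 tert-butyl ester, 5-OTBS, 8-O-TMP, 10-OTES | C=C(C(=O)OC(C)(C)C)[C@@H](O[Si](C)(C)C(C)(C)C)[C@H]1OC(=O)C(=C)[C@@H]1[C@@H](ON2C(C)(C)CCCC2(C)C)C[C@@](C)(O[Si](CC)(CC)CC)C=C | intermediate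
23 | C3 trimethylsilyl ester of 24 | C=C(C(=O)O[Si](C)(C)C)[C@@H](O[Si](C)(C)C(C)(C)C)[C@H]1OC(=O)C(=C)[C@@H]1[C@@H](ON2C(C)(C)CCCC2(C)C)C[C@@](C)(O[Si](CC)(CC)CC)C=C | intermediate
24 | C3 carboxylic acid (5-OTBS, 8-O-TMP, 10-OTES) | C=C(C(=O)O)[C@@H](O[Si](C)(C)C(C)(C)C)[C@H]1OC(=O)C(=C)[C@@H]1[C@@H](ON2C(C)(C)CCCC2(C)C)C[C@@](C)(O[Si](CC)(CC)CC)C=C | intermediate
25 | 8-hydroxy C3 carboxylic acid (5-OTBS, 10-OTES) | C=C(C(=O)O)[C@@H](O[Si](C)(C)C(C)(C)C)[C@H]1OC(=O)C(=C)[C@@H]1[C@@H](O)C[C@@](C)(O[Si](CC)(CC)CC)C=C | intermediate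
26 | mixed anhydride of 25 with 2-methyl-6-nitrobenzoic acid | C=C(C(=O)OC(=O)c1c(C)cccc1[N+](=O)[O-])[C@@H](O[Si](C)(C)C(C)(C)C)[C@H]1OC(=O)C(=C)[C@@H]1[C@@H](O)C[C@@](C)(O[Si](CC)(CC)CC)C=C | intermediate
27 | bis-lactone: seven-membered O8–C3 lactone trans-fused to the 6,12-γ-lactone; 5-OTBS; C8 side chain CH2–C(CH3)(OTES)–CH=CH2 | C=C1C(=O)O[C@@H](C[C@@](C)(O[Si](CC)(CC)CC)C=C)[C@H]2C(=C)C(=O)O[C@@H]2[C@@H]1O[Si](C)(C)C(C)(C)C | intermediate
28 | bis-lactone methyl ketone: as 27 with C8 side chain CH2–C(CH3)(OTES)–C(=O)CH3 | C=C1C(=O)O[C@@H](C[C@@](C)(O[Si](CC)(CC)CC)C(C)=O)[C@H]2C(=C)C(=O)O[C@@H]2[C@@H]1O[Si](C)(C)C(C)(C)C | intermediate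
29 | ten-membered 1,3-diketone (C1, C3) with 8-OH, 10-OTES, 5-OTBS and the 6,12-lactone | O=C1CC(=O)C(=C)[C@@H](O[Si](C)(C)C(C)(C)C)[C@H]2OC(=O)C(=C)[C@@H]2[C@@H](O)C[C@@]1(C)O[Si](CC)(CC)CC | intermediate
30 | 8-O-demethacryloyl-5-O-TBS-isogoiazensolide | O[C@H]1C[C@@]2(C)OC(=CC2=O)C(=C)[C@@H](O[Si](C)(C)C(C)(C)C)[C@H]2OC(=O)C(=C)[C@@H]21 | intermediate
31 | 5-O-TBS-isogoiazensolide | C=C(C)C(=O)O[C@H]1C[C@@]2(C)OC(=CC2=O)C(=C)[C@@H](O[Si](C)(C)C(C)(C)C)[C@H]2OC(=O)C(=C)[C@@H]21 | intermediate
32 | isogoiazensolide | C=C(C)C(=O)O[C@H]1C[C@@]2(C)OC(=CC2=O)C(=C)[C@@H](O)[C@H]2OC(=O)C(=C)[C@@H]21 | target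

**Totals**
Total step count: 19. Longest linear sequence: 15 (steps 1–6 and 11–19).

**Steps most likely to fail**

Step 17 (Proposed new method). The enolate may acylate at the γ-lactone carbonyl or add in conjugate fashion instead of attacking C3. The freed C8 hydroxyl may translactonise the 6,12-lactone, or close onto C1 in the acid phase instead of O10 closing onto C3. The fallback uses known reactions, sets out from 28 and returns at 30. The tertiary silyl ether is first removed (HF·pyridine/pyridine, 0 °C) to give the free α-hydroxy ketone F1. Potassium tert-butoxide (THF, −40 → 0 °C) then moves the C3 acyl group from O8 to the neighbouring O10 (1,3-acyl migration of a 1,3-diol monoester), giving the nine-membered α-acyloxy ketone F2. F2 is not isolated: it undergoes Baker–Venkataraman O→C acyl transfer through a five-membered transition state, and TsOH dehydrates the resulting hemiketal to 30. Here the O10–C3 bond exists before the C2–C3 bond is made, so the sense of furanone closure is fixed.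

Step 11. Facial selectivity at C7 may be poor or reversed if the C8 stereocenter and the aldehyde prove to be a mismatched pair, and anti selectivity may erode. The fallback sets out from 4 and returns at 27, and makes the C8 epimer on purpose. Step 3 with the enantiomeric amine catalyst gives the (2R,4R)-aldehyde F3, which is taken through the operations of steps 4–6 (adduct F4, bromide F5, bromo alcohol F6). Allylation of 17 then goes through allylchromium F7 to diol F8; in this pairing the opposite intrinsic face preference delivers the needed C7 configuration. Oxidative lactonisation follows (hydroxy enal F9, lactol F10, lactone F11), then ester cleavage (silyl ester F12, acid F13) and N–O cleavage to the 8-epi hydroxy acid F14. The seven-membered lactone is finally closed by Mitsunobu lactonisation (PPh3, DIAD, toluene, high dilution), which inverts C8 and gives 27.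

Step 16. The vinyl group sits on a quaternary, silyloxy-bearing carbon, so oxidation may be slow or turn to the anti-Markovnikov aldehyde. The fallback sets out from 27 and returns at 28, and replaces C2 instead of oxidising C1. Selective ozonolysis of the isolated vinyl group (1 equiv O3, −78 °C, Me2S; the two electron-poor alkenes react later) goes through ozonide F15 to the C1 aldehyde F16. MeTi(OiPr)3 adds a methyl group chemoselectively to give the carbinol F17, and Dess–Martin oxidation gives 28.

**Further compounds**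
F1 | step 17 | 10-O-desilyl bis-lactone methyl ketone (free tertiary α-hydroxy ketone) | C=C1C(=O)O[C@@H](C[C@@](C)(O)C(C)=O)[C@H]2C(=C)C(=O)O[C@@H]2[C@@H]1O[Si](C)(C)C(C)(C)C
F2 | step 17 | nine-membered O10–C3 lactone (α-acyloxy ketone) with free 8-OH | CC(=O)[C@@]1(C)C[C@H](O)[C@H]2C(=C)C(=O)O[C@@H]2[C@H](O[Si](C)(C)C(C)(C)C)C(=C)C(=O)O1
F3 | step 11 | (2R,4R)-4-methyl-2-(TMP-oxy)-4-(triethylsilyloxy)hex-5-enal | O=C[C@H](ON1C(C)(C)CCCC1(C)C)C[C@@](C)(O[Si](CC)(CC)CC)C=C
F4 | step 11 | C8 epimer of 8 | COC(=O)C(=C)C(O)[C@H](ON1C(C)(C)CCCC1(C)C)C[C@@](C)(O[Si](CC)(CC)CC)C=C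
F5 | step 11 | C8 epimer of 9 | COC(=O)/C(CBr)=C/[C@H](ON1C(C)(C)CCCC1(C)C)C[C@@](C)(O[Si](CC)(CC)CC)C=C
F6 | step 11 | C8 epimer of 10 | OC/C(CBr)=C/[C@H](ON1C(C)(C)CCCC1(C)C)C[C@@](C)(O[Si](CC)(CC)CC)C=C
F7 | step 11 | C8 epimer of 18 | OC/C(C[Cr](Cl)Cl)=C/[C@H](ON1C(C)(C)CCCC1(C)C)C[C@@](C)(O[Si](CC)(CC)CC)C=C
F8 | step 11 | C8 epimer of 19 | C=C(C(=O)OC(C)(C)C)[C@@H](O[Si](C)(C)C(C)(C)C)[C@@H](O)[C@H](C(=C)CO)[C@H](ON1C(C)(C)CCCC1(C)C)C[C@@](C)(O[Si](CC)(CC)CC)C=C
F9 | step 11 | C8 epimer of 20 | C=C(C(=O)OC(C)(C)C)[C@@H](O[Si](C)(C)C(C)(C)C)[C@@H](O)[C@H](C(=C)C=O)[C@H](ON1C(C)(C)CCCC1(C)C)C[C@@](C)(O[Si](CC)(CC)CC)C=C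
F10 | step 11 | C8 epimer of 21 | C=C(C(=O)OC(C)(C)C)[C@@H](O[Si](C)(C)C(C)(C)C)[C@H]1OC(O)C(=C)[C@@H]1[C@H](ON2C(C)(C)CCCC2(C)C)C[C@@](C)(O[Si](CC)(CC)CC)C=C
F11 | step 11 | C8 epimer of 22 | C=C(C(=O)OC(C)(C)C)[C@@H](O[Si](C)(C)C(C)(C)C)[C@H]1OC(=O)C(=C)[C@@H]1[C@H](ON2C(C)(C)CCCC2(C)C)C[C@@](C)(O[Si](CC)(CC)CC)C=C
F12 | step 11 | C8 epimer of 23 | C=C(C(=O)O[Si](C)(C)C)[C@@H](O[Si](C)(C)C(C)(C)C)[C@H]1OC(=O)C(=C)[C@@H]1[C@H](ON2C(C)(C)CCCC2(C)C)C[C@@](C)(O[Si](CC)(CC)CC)C=C
F13 | step 11 | C8 epimer of 24 | C=C(C(=O)O)[C@@H](O[Si](C)(C)C(C)(C)C)[C@H]1OC(=O)C(=C)[C@@H]1[C@H](ON2C(C)(C)CCCC2(C)C)C[C@@](C)(O[Si](CC)(CC)CC)C=C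
F14 | step 11 | C8 epimer of 25 (8-epi hydroxy acid) | C=C(C(=O)O)[C@@H](O[Si](C)(C)C(C)(C)C)[C@H]1OC(=O)C(=C)[C@@H]1[C@H](O)C[C@@](C)(O[Si](CC)(CC)CC)C=C
F15 | step 16 | ozonide of 27 at the vinyl group | C=C1C(=O)O[C@@H](C[C@@](C)(O[Si](CC)(CC)CC)C3OOCO3)[C@H]2C(=C)C(=O)O[C@@H]2[C@@H]1O[Si](C)(C)C(C)(C)C
F16 | step 16 | C1 aldehyde (C8 side chain CH2–C(CH3)(OTES)–CHO) | C=C1C(=O)O[C@@H](C[C@@](C)(O[Si](CC)(CC)CC)C=O)[C@H]2C(=C)C(=O)O[C@@H]2[C@@H]1O[Si](C)(C)C(C)(C)C
F17 | step 16 | C1 carbinol (C8 side chain CH2–C(CH3)(OTES)–CH(OH)CH3, C1 epimers) | C=C1C(=O)O[C@@H](C[C@@](C)(O[Si](CC)(CC)CC)C(C)O)[C@H]2C(=C)C(=O)O[C@@H]2[C@@H]1O[Si](C)(C)C(C)(C)C
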